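A small charge of L, 16 mM against 0.16 M of D, begins short chains, and this flask is followed only up to 15.0 h.

in all of them: D 0.16 M
- south-west: L 16 mM; the very flask that is asked about, followed so far
- north-west: L 11 mM; run made earlier
- flask: L 16 mM; time 30 h

- south-west (time / h: G / %, D / %): 2.00: 10, 87; 5.00: 18, 82; 10.0: 25, 77; 15.0: 33, 66
- north-west (time / h: G / %, D / %): 1.50: 5, 92; 4.00: 9, 90; 10.0: 17, 82; 20.0: 29, 74

(each reading ± 1.5 percentage points)

- the average divides the monomer in chains by the number of chains begun, living and dead together
- the earlier runs were read with a standard deviation of 1.5 percentage points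
- on the list of suspects stand: D + L -> Z + G; D + Z -> G + Z; G + Z -> D + Z; Z -> E
- the earlier runs do not show the number of chains; that part of a forecast is a guess

1. average number of monomer units in a chain (chains begun, living or dead) at 30 h
2. part of the D that has reacted at 30 h

How do you get dp from c? If each L begins one chain and L has been consumed by 30 h, dp is c times charged [D] over charged [L], which is 10.0, the target degree of polymerisation. The consumption of L is a guess, since the runs do not show chains.

And c? In this flask, −ln[D] rises at a reading of 0.0217 h⁻¹ between 5.00 h and 15.0 h. Carried on from the last reading, that gives a first answer of 52.3%.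

Is that pace steady? The north-west run's last interval, scaled by charged [L], reads 0.0149 h⁻¹, which is slower, though within readings scattered by 1.5 percentage points. Going round again with it, I commit to c = 47.2% and dp = 4.72.

The forecast differs from my reckoning: it says dp 5.3 (4.3 to 6.6) and c 52% (43% to 60%), taking the rate as “roughly proportional to the living ends”.

The flask gives dp 4.30 and c 43.0%.

    D + L → Z + G (k = 0.120 M⁻¹ min⁻¹)
    D + Z → G + Z, rate k2*[Z]*[D] (k = 0.0320 M⁻¹ min⁻¹)
    G + Z → D + Z, rate k3*[Z] as long as [G] is above zero (k = 0.00130 min⁻¹)
    Z → E (k = 2.70 × 10⁻⁴ min⁻¹)

The forecast's c stands 9 points above this. With L at 0%, c times the target gives 4.30, the flask's dp. The neighbour with 0.027 M of L has c 57.4%, and its ratio gives 3.40 against a simulated 3.40. This flask is not at rest at 30 h: G is made 2.25 times faster than it is used up, and Z stands at 0.00999 M. By 300 h, Z has dropped to 1.26 × 10⁻⁴ M, E has risen to 0.0159 M, and c has reached 64.8%, so the target gives 6.48, matching the computed dp of 6.48.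

All runs stem from a simulated flask on assumed constants; scatter was added.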